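## Structural features

Cudraflavone C is a flavone made of three rings. Ring A is a phloroglucinol-type benzene (C4a to C8a) with OH on C5 and C7, a 3-methylbut-2-enyl (prenyl) group on C6 and H on C8. Ring C is the fused 4-pyranone (O1, C2, C3, C4=O), and ring B is a resorcinol (OH on C2' and C4') joined to C2 through C1'. A second prenyl group sits on C3, so the C2–C1' bond is flanked by the C3 prenyl group and the C2' oxygen. There is no stereocentre and no stereogenic double bond, so every problem is one of regiochemistry: prenyl on C6 and not C8, C- and not O-alkylation, and a 2',4' and not a 3',5' oxygen pattern on ring B. The fragile parts are the two trisubstituted olefins, which can cyclise onto neighbouring phenols or hydrate under acid, and the electron-rich polyphenol, which oxidises easily. The real difficulty is to load C2, C3 and C6 with carbon substituents without a hindered aryl–aryl coupling at C2 and without C6/C8 ambiguity. The key step uses the fact that ring B is a 1,3-dioxygenated benzene: its C2' and C4' oxygens match the C6 and C4 oxygens of a 4,6-bis(silyloxy)-2-pyranone and its C1'–C6' edge matches an ethynyl group on C2 of the chromone.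

## Logic of the disconnections

26 to 25 to 24: the two O–CH2 acetal bonds on O5 and O7 are cut first, then the two O–Si bonds on O2' and O4'. The acetals are needed earlier as metalation directors and to keep ring A free of OH groups during the cycloaddition; the silyl groups are what the cycloaddition delivers. Nothing is gained in skeleton. The demand is a buffered fluoride step and then an acid step mild enough to spare the prenyl olefins next to the freed phenols.

24 to 19 and 22: the bonds C1'–C2' and C5'–C6' are cut, with CO2 notionally put back between C2' and C5'. This removes the whole of ring B and avoids making the doubly ortho-substituted C2–C1' bond by coupling. The 25-carbon flavone becomes a chromone with a two-carbon handle plus a five-carbon heterocycle. The demand is one regiochemistry (C3 of 22 to the terminal alkyne carbon of 19) under neutral thermal conditions.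

22 to 21 to 20: two O–Si bonds are cut, then the anhydride C–O bond. This takes the diene back to a cheap symmetrical diacid. The demand is O-silylation at the C4 oxygen and at one anhydride oxygen, and anhydrous handling of 22.

19 to 18 to 16 and 17: the C(sp)–Si bond is cut, then the C2–C(sp) bond. A cross-coupling at an iodinated C2 is the most reliable way to attach two carbons there. The demand is a desilylation that adds no nucleophile to the activated alkyne.

16 to 14: the C2–I bond is cut. With C3 substituted, C2–H is the only acidic position of ring C, so 14 needs no other handle. The demand is a base that metalates C2 without attacking C4=O or the acetals.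

14 to 12: O1–C2 and C2–C3 are cut, which removes the one carbon C2 and opens ring C to an ortho-hydroxyaryl ketone. The demand is that the free OH of 12 stands para to the ring prenyl group, so that this group ends on C6 and not C8.

12 to 11 to 6 and 9: the O–Si bond is cut, then the aryl–acyl bond C4–C4a. The acyl chain of 9 already carries the future C3 prenyl group, so no later alkylation of ring C is needed. The demand is ring lithiation of 6 between the silyloxy and one acetal oxygen, without silyl migration.

9 to 7: the amide C–N bond is cut, leading to a simple unsaturated acid. The demand is only a neutral activation.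

6 to 3 and 4: the aryl–CH2 bond of the ring prenyl group is cut. In 3 only one C–H lies between two acetal oxygens, so the site is unambiguous and the product stays symmetric. The demand is attack at the primary carbon of 4 without allylic transposition.

3 to 2 to 1: the O–Si bond and two O–CH2 bonds are cut. Giving the third oxygen a different group decides which oxygen becomes O1. The demand is acceptance of a statistical bis-alkylation of 1.

## Other disconnections considered

Alternative 1: The cut is C4a–C5, which opens ring A to a β-keto ester chain on C8a of a 2-aryl-3-prenyl-4-pyranone. The precursor is the keto ester A2, a methyl 3-oxo-2-prenylbutanoate whose C4 is bonded to C6 of 2-(2,4-bis(methoxymethoxy)phenyl)-3-prenyl-4H-pyran-4-one. In the forward step a base would deprotonate the C8 methylene of A2, the vinylogous enolate would attack the ester through C4a (Claisen-type condensation), and enolisation would give the 5,7-diol A1, which is cudraflavone C 2',4'-bis(methoxymethyl) ether.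
- In its favour: ring A of A1 would arise with both phenols free and with the prenyl group fixed on C6 by the chain of A2. On C6/C8 control it is the equal of the chosen plan. Only one deprotection would follow A1, which is better than the two after step 13. The mechanism follows well-known polyketide-type ring closures, so on precedent it is ahead of step 13.
- Against it: the keto ester A2 is a polycarbonyl compound whose assembly needs several acylation steps. Its most acidic proton is C6–H between ketone and ester, so the ester is deactivated unless a polyanion is formed, and strong base invites pyranone opening and retro-Claisen cleavage. The hindered C2–C1' junction must still be set earlier.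
- Comparison: the route through A2 and A1 is better on end-game and precedent, worse on precursor complexity and on control of the enolisation site; the overall step count is estimated to be similar or somewhat higher.

Alternative 2: The cuts are O1–C8a, C4–C4a and O1–C2, which divide ring C between an aryne precursor and an acid. The aryne precursor is the silyl triflate A4, 3,5-bis(methoxymethoxy)-4-prenyl-2-(trimethylsilyl)phenyl trifluoromethanesulfonate. The acid is A5, 3-(2,4-bis(methoxymethoxy)phenyl)-3-methoxy-2-prenylprop-2-enoic acid. With CsF, the aryne from A4 would take up the carboxylate oxygen of A5 at C8a, the aryl anion at C4a would capture the acyl carbon, and the new phenoxide would displace methoxide at C2 to give A3, the 5,7,2',4'-tetrakis(methoxymethyl) ether of cudraflavone C.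
- In its favour: joining A4 and A5 is the most convergent of the four plans, and here it is better than the chosen plan. The 3-alkoxy effect on the aryne from A4 directs the oxygen to C8a and the anion to C4a, which is the required sense, so C6/C8 control is equal. Aryne insertion into carboxylic acids is an established reaction type, so the mechanism is better precedented than step 13. One acid step on A3 would finish the synthesis, against two in the chosen plan.
- Against it: the silyl triflate A4 is a pentasubstituted benzene and the acid A5 a tetrasubstituted β-methoxyacrylic acid, each several steps. The acyl carbon of A5 is hindered and deactivated by the β-methoxy group, so plain O-arylation or protonation of the aryl anion could win over acyl transfer.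
- Comparison: total step count is estimated to be similar, with a shorter longest linear sequence, but the C2–C1' bond must be made inside A5, and the end-game from A3 exposes four acetals to acid at once.

Alternative 3: The cuts are C8–C8a, C5–C6, C7–C8 and C4a–C5, which remove ring A. The precursors are the diazoketone A7 and the siloxyalkyne A8. The diazoketone A7 is a 4-pyranone with the 2,4-bis(methoxymethoxy)phenyl group on C2, the prenyl group on C3 and a diazoacetyl group on C6. The siloxyalkyne A8 is the triisopropylsilyl ynol ether of 5-methylhex-4-en-1-yne, with the silyloxy group on C1. Irradiation of A7 together with A8 would trigger Wolff rearrangement to a vinylketene, [2+2] addition to the siloxyalkyne, four-electron opening of the cyclobutenone and six-electron electrocyclisation, to give A6, the 7-triisopropylsilyl 2',4'-bis(methoxymethyl) ether of cudraflavone C.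
- In its favour: the whole substitution pattern of ring A in A6 (free 5-OH, silylated 7-O, prenyl on C6) would be written by the mechanism, which is equal or better than the chosen plan on regiocontrol. The reaction type is established for vinyl diazoketones, so precedent is better than for step 13. Two deprotections would follow A6, equal to the chosen plan.
- Against it: the diazoacetyl group of A7 has to be installed with diazomethane or by a diazo-transfer sequence. The 4-pyranone chromophore of A7 is itself photolabile under the irradiation. The siloxyalkyne A8 is hydrolytically sensitive and not trivial to make.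
- Comparison: the step count through A7, A8 and A6 is estimated to be comparable; the chosen plan avoids diazo and photochemical steps but accepts a cycloaddition without direct precedent.

Key step: step 13

Assumption: 5-methylhex-4-enoic acid (7) is taken as a purchasable building block; it is otherwise two routine steps from 2-methylbut-3-en-2-ol (ortho ester Claisen rearrangement, saponification).
Remark: organometallic intermediates are drawn as monomers; 23 is a racemic transient whose bridgehead centres vanish on loss of CO2.

## Route

Step 1
Reactants: 1 phloroglucinol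
Product: 2 3,5-bis(methoxymethoxy)phenol
Conditions: MOMCl (2.0 equiv), i-Pr2NEt (2.2 equiv), DMF, 0 °C to rt
Reagents that add atoms: chloromethyl methyl ether, COCCl
Why: O-alkylation of the phenol with the chloromethyl ether; with two equivalents the bis-ether should be the main component of a statistical mixture and is separable because it keeps one acidic OH, while mono- and tris-ethers can be recycled.

Step 2
Reactants: 2 3,5-bis(methoxymethoxy)phenol
Product: 3 [3,5-bis(methoxymethoxy)phenoxy]tri(propan-2-yl)silane
Conditions: TIPSCl, imidazole, DMF, rt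
Reagents that add atoms: chlorotri(propan-2-yl)silane, CC(C)[Si](Cl)(C(C)C)C(C)C
Why: Imidazole-promoted silylation of a phenol; the bulky silyl ether resists alkyllithiums, is a poor ortho-director and marks the oxygen that will become O1.

Step 3
Reactants: 3 [3,5-bis(methoxymethoxy)phenoxy]tri(propan-2-yl)silane; 4 1-bromo-3-methylbut-2-ene
Product: 6 [3,5-bis(methoxymethoxy)-4-(3-methylbut-2-en-1-yl)phenoxy]tri(propan-2-yl)silane, via 4-lithiated aryl silyl ether 5 (not isolated)
Conditions: n-BuLi, THF, 0 °C; CuI (10 mol%), then 4, −78 °C to rt
Reagents that add atoms: none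
Why: Directed ortho-metalation at the only C–H flanked by two chelating acetal oxygens, then copper-catalysed SN2 alkylation at the primary carbon of the allylic bromide; the product stays symmetric, so either remaining ring position is equivalent.

Step 4
Reactants: 7 5-methylhex-4-enoic acid
Product: 9 N-methoxy-N,5-dimethylhex-4-enamide, via acyl imidazolide 8 (not isolated)
Conditions: CDI, CH2Cl2, rt; then MeNHOMe·HCl, rt
Reagents that add atoms: N,O-dimethylhydroxylamine hydrochloride, CNOC.Cl
Why: Amide formation through carbonyldiimidazole activation; the neutral conditions leave the trisubstituted olefin untouched.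

Step 5
Reactants: 6 [3,5-bis(methoxymethoxy)-4-(3-methylbut-2-en-1-yl)phenoxy]tri(propan-2-yl)silane; 9 N-methoxy-N,5-dimethylhex-4-enamide
Product: 11 1-[2,4-bis(methoxymethoxy)-3-(3-methylbut-2-en-1-yl)-6-{[tri(propan-2-yl)silyl]oxy}phenyl]-5-methylhex-4-en-1-one, via 2-lithiated arene 10 (not isolated)
Conditions: s-BuLi, TMEDA, THF, −78 °C; then 9, −78 to −20 °C; then H2O
Reagents that add atoms: none
Why: A second directed ortho-metalation next to an acetal oxygen, followed by Weinreb ketone synthesis, which stops at the ketone; keeping the aryllithium at −78 °C should suppress the O-to-C silyl shift (retro-Brook rearrangement).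

Step 6
Reactants: 11 1-[2,4-bis(methoxymethoxy)-3-(3-methylbut-2-en-1-yl)-6-{[tri(propan-2-yl)silyl]oxy}phenyl]-5-methylhex-4-en-1-one
Product: 12 1-[6-hydroxy-2,4-bis(methoxymethoxy)-3-(3-methylbut-2-en-1-yl)phenyl]-5-methylhex-4-en-1-one
Conditions: TBAF, AcOH (1:1), THF, 0 °C to rt
Reagents that add atoms: none
Why: Fluoride cleavage of the aryl silyl ether, driven by the Si–F bond and buffered by acetic acid; the acetals, ketone and olefins are inert, and the freed OH is the one para to the ring prenyl group.

Step 7
Reactants: 12 1-[6-hydroxy-2,4-bis(methoxymethoxy)-3-(3-methylbut-2-en-1-yl)phenyl]-5-methylhex-4-en-1-one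
Product: 14 5,7-bis(methoxymethoxy)-3,6-bis(3-methylbut-2-en-1-yl)-4H-chromen-4-one, via enaminone 13 (not isolated)
Conditions: t-BuOCH(NMe2)2 (2 equiv), PhMe, 90 °C; then AcOH, rt
Reagents that add atoms: tert-butoxybis(dimethylamino)methane, CN(C)C(OC(C)(C)C)N(C)C
Why: Aminomethylenation of the ketone α-methylene, then addition–elimination of the ortho-phenol at the enaminone β-carbon with loss of dimethylamine, the standard enaminone route to 3-substituted chromones; the tert-butoxy aminal cannot O-methylate the phenol, and the position of the OH places the ring prenyl group on C6.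

Step 8
Reactants: 14 5,7-bis(methoxymethoxy)-3,6-bis(3-methylbut-2-en-1-yl)-4H-chromen-4-one
Product: 16 2-iodo-5,7-bis(methoxymethoxy)-3,6-bis(3-methylbut-2-en-1-yl)-4H-chromen-4-one, via chromon-2-ylzinc chloride 15 (not isolated)
Conditions: TMPZnCl·LiCl (1.3 equiv), THF, 25 °C; then I2 (1.2 equiv), 0 °C
Reagents that add atoms: iodine, II
Why: With C3 blocked, C2–H next to the ring oxygen is the most acidic position and the zinc amide should metalate it without adding to C4=O (directed zincation of a chromone); iodinolysis of the C–Zn bond gives the iodide.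

Step 9
Reactants: 16 2-iodo-5,7-bis(methoxymethoxy)-3,6-bis(3-methylbut-2-en-1-yl)-4H-chromen-4-one; 17 ethynyltrimethylsilane
Product: 18 5,7-bis(methoxymethoxy)-3,6-bis(3-methylbut-2-en-1-yl)-2-[(trimethylsilyl)ethynyl]-4H-chromen-4-one
Conditions: Pd(PPh3)2Cl2 (3 mol%), CuI (5 mol%), Et3N, THF, rt
Reagents that add atoms: none
Why: Sonogashira coupling; the 2-iodochromone is an electron-poor vinylogous acyl iodide that should add to zerovalent palladium at room temperature.

Step 10
Reactants: 18 5,7-bis(methoxymethoxy)-3,6-bis(3-methylbut-2-en-1-yl)-2-[(trimethylsilyl)ethynyl]-4H-chromen-4-one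
Product: 19 2-ethynyl-5,7-bis(methoxymethoxy)-3,6-bis(3-methylbut-2-en-1-yl)-4H-chromen-4-one
Conditions: TBAF (1.05 equiv), AcOH (1.2 equiv), THF, −20 °C
Reagents that add atoms: none
Why: Protodesilylation of an alkynylsilane by fluoride; the acetic acid buffer and low temperature keep basic species from adding to the activated alkyne.

Step 11
Reactants: 20 3-oxopentanedioic acid
Product: 21 3-oxopentanedioic anhydride (oxane-2,4,6-trione)
Conditions: Ac2O, AcOH, 0 to 10 °C
Reagents that add atoms: none
Why: Cyclodehydration of a 1,5-diacid to the six-membered anhydride, which is largely the 4-hydroxy enol; low temperature avoids C-acetylation and decarboxylation.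

Step 12
Reactants: 21 3-oxopentanedioic anhydride (oxane-2,4,6-trione)
Product: 22 4,6-bis(tert-butyldimethylsilyloxy)-2H-pyran-2-one
Conditions: TBSOTf (2.2 equiv), Et3N (2.5 equiv), Et2O, 0 °C; filtered under N2 and used at once
Reagents that add atoms: tert-butyldimethylsilyl trifluoromethanesulfonate, CC(C)(C)[Si](C)(C)OS(=O)(=O)C(F)(F)F
Why: Soft enolisation and O-silylation, the reaction type that turns β-dicarbonyl compounds and cyclic anhydrides into silyloxy-substituted heteroaromatics; the acidic 4-enol is silylated first, after which silylation of either anhydride oxygen gives the same 2-pyranone.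

Step 13
Reactants: 19 2-ethynyl-5,7-bis(methoxymethoxy)-3,6-bis(3-methylbut-2-en-1-yl)-4H-chromen-4-one; 22 4,6-bis(tert-butyldimethylsilyloxy)-2H-pyran-2-one
Product: 24 2-[2,4-bis(tert-butyldimethylsilyloxy)phenyl]-5,7-bis(methoxymethoxy)-3,6-bis(3-methylbut-2-en-1-yl)-4H-chromen-4-one (cudraflavone C 5,7-bis(methoxymethyl) 2',4'-bis(tert-butyldimethylsilyl) ether), via bridged lactone adduct 23 (not isolated)
Conditions: 22 (2.5 equiv), BHT (cat.), PhMe, 110 °C, sealed tube, N2
Reagents that add atoms: none
Why: Proposed new method: a normal-electron-demand [4+2] cycloaddition between the electron-rich diene C3=C4–C5=C6 of 22 and the electron-poor alkyne of 19, followed by cycloreversion of the bridged lactone 23 with loss of CO2; the closest known reaction types are the thermal Diels–Alder/decarboxylation of 2-pyranones with alkynes to give benzenes and the cycloaddition–aromatisation of 1-alkoxy-3-silyloxybutadienes with ynones, neither shown for a 4,6-bis(silyloxy)-2-pyranone or a 2-ethynylchromone. Both silyloxy groups raise the HOMO and put its largest terminal coefficient on C3 of 22 (β to the C4 oxygen, δ to the C6 oxygen), while conjugation with C2=C3–C4=O makes the terminal alkyne carbon of 19 the vinylogous Michael position with the largest LUMO coefficient. Asynchronous bond formation should therefore join C3 of 22 to the terminal carbon (C5'–C6') and C6 of 22 to the internal carbon (C1'–C2'), which is the regiochemistry of the 2',4'-dioxygenated ring and the only selectivity the step needs; the opposite orientation would give the 3',5'-isomer. Ring B is closed as a six-membered carbocycle by this intermolecular [4+2] addition, not by a chain cyclisation, and becomes aromatic when 23 expels CO2 in a retro-[4+2] step. No stereocentre is created in 24; the two bridgehead centres of 23 are fixed by the bicycle, racemic and destroyed on loss of CO2. Chemoselectivity rests on the alkyne being the only electron-poor, unhindered π-bond (the prenyl olefins are electron-rich, the C2=C3 bond is tetrasubstituted), and the absence of free OH in 19 prevents silyl transfer from 22. A stepwise Mukaiyama–Michael addition through C3 followed by ring closure would lead to the same adduct, so concertedness is not required.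

Step 14
Reactants: 24 2-[2,4-bis(tert-butyldimethylsilyloxy)phenyl]-5,7-bis(methoxymethoxy)-3,6-bis(3-methylbut-2-en-1-yl)-4H-chromen-4-one
Product: 25 2-(2,4-dihydroxyphenyl)-5,7-bis(methoxymethoxy)-3,6-bis(3-methylbut-2-en-1-yl)-4H-chromen-4-one
Conditions: TBAF (2.2 equiv), AcOH (2.5 equiv), THF, 0 °C
Reagents that add atoms: none
Why: Fluoride cleavage of the two aryl silyl ethers; the buffer avoids a free, oxidisable resorcinolate, and the acetals are stable to fluoride.

Step 15
Reactants: 25 2-(2,4-dihydroxyphenyl)-5,7-bis(methoxymethoxy)-3,6-bis(3-methylbut-2-en-1-yl)-4H-chromen-4-one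
Product: 26 cudraflavone C
Conditions: HCl (3 M aq., cat.), MeOH, 40 °C, stopped at full conversion
Reagents that add atoms: none
Why: Acid-catalysed acetal exchange with methanol removes both methoxymethyl groups, the chelated 5-acetal first; mild acid and temperature are chosen so that the prenyl olefins should not cyclise onto the freed phenols.

## Compound list

1 | phloroglucinol | Oc1cc(O)cc(O)c1 | starting material
2 | 3,5-bis(methoxymethoxy)phenol | COCOc1cc(O)cc(OCOC)c1 | intermediate
3 | [3,5-bis(methoxymethoxy)phenoxy]tri(propan-2-yl)silane | COCOc1cc(OCOC)cc(O[Si](C(C)C)(C(C)C)C(C)C)c1 | intermediate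
4 | 1-bromo-3-methylbut-2-ene (prenyl bromide) | CC(C)=CCBr | starting material
5 | [2,6-bis(methoxymethoxy)-4-{[tri(propan-2-yl)silyl]oxy}phenyl]lithium (not isolated) | [Li]c1c(OCOC)cc(O[Si](C(C)C)(C(C)C)C(C)C)cc1OCOC | intermediate
6 | [3,5-bis(methoxymethoxy)-4-(3-methylbut-2-en-1-yl)phenoxy]tri(propan-2-yl)silane | COCOc1cc(O[Si](C(C)C)(C(C)C)C(C)C)cc(OCOC)c1CC=C(C)C | intermediate
7 | 5-methylhex-4-enoic acid | CC(C)=CCCC(=O)O | starting material
8 | 1-(1H-imidazol-1-yl)-5-methylhex-4-en-1-one (not isolated) | CC(C)=CCCC(=O)n1ccnc1 | intermediate
9 | N-methoxy-N,5-dimethylhex-4-enamide | CC(C)=CCCC(=O)N(C)OC | intermediate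
10 | [2,4-bis(methoxymethoxy)-3-(3-methylbut-2-en-1-yl)-6-{[tri(propan-2-yl)silyl]oxy}phenyl]lithium (not isolated) | [Li]c1c(O[Si](C(C)C)(C(C)C)C(C)C)cc(OCOC)c(CC=C(C)C)c1OCOC | intermediate
11 | 1-[2,4-bis(methoxymethoxy)-3-(3-methylbut-2-en-1-yl)-6-{[tri(propan-2-yl)silyl]oxy}phenyl]-5-methylhex-4-en-1-one | CC(C)=CCCC(=O)c1c(O[Si](C(C)C)(C(C)C)C(C)C)cc(OCOC)c(CC=C(C)C)c1OCOC | intermediate
12 | 1-[6-hydroxy-2,4-bis(methoxymethoxy)-3-(3-methylbut-2-en-1-yl)phenyl]-5-methylhex-4-en-1-one | CC(C)=CCCC(=O)c1c(O)cc(OCOC)c(CC=C(C)C)c1OCOC | intermediate
13 | (2E)-2-[(dimethylamino)methylidene]-1-[6-hydroxy-2,4-bis(methoxymethoxy)-3-(3-methylbut-2-en-1-yl)phenyl]-5-methylhex-4-en-1-one (not isolated; geometry immaterial) | CN(C)/C=C(\CC=C(C)C)C(=O)c1c(O)cc(OCOC)c(CC=C(C)C)c1OCOC | intermediate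
14 | 5,7-bis(methoxymethoxy)-3,6-bis(3-methylbut-2-en-1-yl)-4H-chromen-4-one | COCOc1cc2occ(CC=C(C)C)c(=O)c2c(OCOC)c1CC=C(C)C | intermediate
15 | [5,7-bis(methoxymethoxy)-3,6-bis(3-methylbut-2-en-1-yl)-4-oxo-4H-chromen-2-yl]zinc chloride (not isolated) | Cl[Zn]c1oc2cc(OCOC)c(CC=C(C)C)c(OCOC)c2c(=O)c1CC=C(C)C | intermediate
16 | 2-iodo-5,7-bis(methoxymethoxy)-3,6-bis(3-methylbut-2-en-1-yl)-4H-chromen-4-one | Ic1oc2cc(OCOC)c(CC=C(C)C)c(OCOC)c2c(=O)c1CC=C(C)C | intermediate
17 | ethynyltrimethylsilane | C#C[Si](C)(C)C | starting material
18 | 5,7-bis(methoxymethoxy)-3,6-bis(3-methylbut-2-en-1-yl)-2-[(trimethylsilyl)ethynyl]-4H-chromen-4-one | C[Si](C)(C)C#Cc1oc2cc(OCOC)c(CC=C(C)C)c(OCOC)c2c(=O)c1CC=C(C)C | intermediate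
19 | 2-ethynyl-5,7-bis(methoxymethoxy)-3,6-bis(3-methylbut-2-en-1-yl)-4H-chromen-4-one | C#Cc1oc2cc(OCOC)c(CC=C(C)C)c(OCOC)c2c(=O)c1CC=C(C)C | intermediate
20 | 3-oxopentanedioic acid | O=C(O)CC(=O)CC(=O)O | starting material
21 | 3-oxopentanedioic anhydride (oxane-2,4,6-trione) | O=C1CC(=O)OC(=O)C1 | intermediate
22 | 4,6-bis(tert-butyldimethylsilyloxy)-2H-pyran-2-one | CC(C)(C)[Si](C)(C)Oc1cc(O[Si](C)(C)C(C)(C)C)oc(=O)c1 | intermediate
23 | 1,5-bis(tert-butyldimethylsilyloxy)-7-[5,7-bis(methoxymethoxy)-3,6-bis(3-methylbut-2-en-1-yl)-4-oxo-4H-chromen-2-yl]-2-oxabicyclo[2.2.2]octa-5,7-dien-3-one (racemic, not isolated) | O=C1OC2(O[Si](C)(C)C(C)(C)C)C=C(O[Si](C)(C)C(C)(C)C)C1C=C2c1oc2cc(OCOC)c(CC=C(C)C)c(OCOC)c2c(=O)c1CC=C(C)C | intermediate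
24 | 2-[2,4-bis(tert-butyldimethylsilyloxy)phenyl]-5,7-bis(methoxymethoxy)-3,6-bis(3-methylbut-2-en-1-yl)-4H-chromen-4-one | CC(C)=CCc1c(OCOC)cc2oc(-c3ccc(O[Si](C)(C)C(C)(C)C)cc3O[Si](C)(C)C(C)(C)C)c(CC=C(C)C)c(=O)c2c1OCOC | intermediate
25 | 2-(2,4-dihydroxyphenyl)-5,7-bis(methoxymethoxy)-3,6-bis(3-methylbut-2-en-1-yl)-4H-chromen-4-one | CC(C)=CCc1c(OCOC)cc2oc(-c3ccc(O)cc3O)c(CC=C(C)C)c(=O)c2c1OCOC | intermediate
26 | cudraflavone C, 2-(2,4-dihydroxyphenyl)-5,7-dihydroxy-3,6-bis(3-methylbut-2-en-1-yl)-4H-chromen-4-one | CC(C)=CCc1c(O)cc2oc(-c3ccc(O)cc3O)c(CC=C(C)C)c(=O)c2c1O | target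

## Step count and least certain steps

Total step count: 15. Longest linear sequence: 12 steps (steps 1, 2, 3, 5, 6, 7, 8, 9, 10, 13, 14, 15).

Step 13 (key step, proposed new method). Most likely to go wrong: conjugate addition of the silyl ketene acetal part of 22 through C5 without ring closure, reversal of the regiochemistry, or thermal oligomerisation of the terminal ynenone before cycloaddition, because the pairing of this diene with this dienophile is untested and 22 has two nucleophilic carbons. Fallback with known chemistry, from 16 back to 24: commercial 4-bromoresorcinol would be silylated (TBSCl, imidazole, DMF) to 1-bromo-2,4-bis(tert-butyldimethylsilyloxy)benzene F1. Miyaura borylation (B2pin2, Pd(dppf)Cl2, KOAc, dioxane, 80 °C) would give 2-[2,4-bis(tert-butyldimethylsilyloxy)phenyl]-4,4,5,5-tetramethyl-1,3,2-dioxaborolane F2. Suzuki–Miyaura coupling of F2 with 16 (Pd(OAc)2, SPhos, K3PO4, PhMe/H2O, 80 °C) would give 24. Any silyl ether lost under the basic conditions does not matter, since step 14 removes both; the price is the hindered coupling next to the C3 prenyl group.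

Step 12. Most likely to go wrong: hydrolytic loss of the ketene-acetal silyl group during isolation, or amine-induced ring opening and decarboxylation of 21, because 22 is a mixed acyl silyl ketene acetal. Fallback, from 19 back to 25, replacing the diene: methyl acetoacetate would be silylated (TMSCl, Et3N) to methyl 3-(trimethylsilyloxy)but-2-enoate F3. Deprotonation and a second silylation (LDA, TMSCl, THF, −78 °C) would give 1-methoxy-1,3-bis(trimethylsilyloxy)buta-1,3-diene F4. Cycloaddition of F4 with 19 (PhMe, 60 to 80 °C) should give the cyclohexadiene adduct F5 (not isolated) with the same orientation. Mild acidic work-up (pyridinium p-toluenesulfonate, wet THF) would eliminate methanol, hydrolyse the trimethylsilyl ethers and give 25 directly.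

Step 5. Most likely to go wrong: O-to-C silyl migration in the ortho-lithiated silyl ether, competing deprotonation of the benzylic–allylic CH2 flanked by two acetals, or proton transfer from 9 to the hindered aryllithium. Fallback, from 6 back to 12: desilylation of 6 (TBAF, AcOH, THF) would give 3,5-bis(methoxymethoxy)-4-(3-methylbut-2-en-1-yl)phenol F6. Magnesium-mediated ortho-formylation (MgCl2, Et3N, paraformaldehyde, MeCN, reflux) would give 6-hydroxy-2,4-bis(methoxymethoxy)-3-(3-methylbut-2-en-1-yl)benzaldehyde F7. Addition of (4-methylpent-3-en-1-yl)magnesium bromide (2.2 equiv, THF, 0 °C) would give racemic 1-[6-hydroxy-2,4-bis(methoxymethoxy)-3-(3-methylbut-2-en-1-yl)phenyl]-5-methylhex-4-en-1-ol F8. Oxidation of the benzylic alcohol with MnO2 (CH2Cl2, rt) would return 12. This is two steps longer but needs no second aryl lithiation.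

Step 10. Most likely to go wrong: conjugate addition of basic or nucleophilic species to the activated alkyne and oligomerisation of the terminal ynenone during desilylation. Fallback, from 16 back to 19 without a silyl alkyne: Negishi coupling of 16 with ethynylzinc bromide (made in the flask from ethynylmagnesium bromide and ZnBr2; Pd(PPh3)4, THF, rt) should give 19 directly; this fallback makes no new compound (F0).

Step 15. Most likely to go wrong: acid-catalysed cyclisation of the C6 prenyl group onto the freed 5- or 7-OH (chroman formation) or hydration of the olefins under protic acid. Fallback, from 25 back to 26 by a non-protic dealkylation: ZnBr2 and propane-1-thiol in CH2Cl2 at 0 °C would cleave the acetals by Lewis-acid activation and capture of the methoxymethyl cation by the thiol, in minutes and without a protic acid; this fallback makes no new compound (F0).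

## Further compounds

F1 | step 13 | 1-bromo-2,4-bis(tert-butyldimethylsilyloxy)benzene | CC(C)(C)[Si](C)(C)Oc1ccc(Br)c(O[Si](C)(C)C(C)(C)C)c1
F2 | step 13 | 2-[2,4-bis(tert-butyldimethylsilyloxy)phenyl]-4,4,5,5-tetramethyl-1,3,2-dioxaborolane | CC(C)(C)[Si](C)(C)Oc1ccc(B2OC(C)(C)C(C)(C)O2)c(O[Si](C)(C)C(C)(C)C)c1
F3 | step 12 | methyl 3-(trimethylsilyloxy)but-2-enoate (alkene geometry not controlled) | COC(=O)C=C(C)O[Si](C)(C)C
F4 | step 12 | 1-methoxy-1,3-bis(trimethylsilyloxy)buta-1,3-diene (geometry of the ketene acetal bond immaterial) | COC(O[Si](C)(C)C)=CC(=C)O[Si](C)(C)C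
F5 | step 12 | 2-[6-methoxy-4,6-bis(trimethylsilyloxy)cyclohexa-1,4-dien-1-yl]-5,7-bis(methoxymethoxy)-3,6-bis(3-methylbut-2-en-1-yl)-4H-chromen-4-one (racemic, not isolated) | COC1(O[Si](C)(C)C)C=C(O[Si](C)(C)C)CC=C1c1oc2cc(OCOC)c(CC=C(C)C)c(OCOC)c2c(=O)c1CC=C(C)C
F6 | step 5 | 3,5-bis(methoxymethoxy)-4-(3-methylbut-2-en-1-yl)phenol | COCOc1cc(O)cc(OCOC)c1CC=C(C)C
F7 | step 5 | 6-hydroxy-2,4-bis(methoxymethoxy)-3-(3-methylbut-2-en-1-yl)benzaldehyde | O=Cc1c(O)cc(OCOC)c(CC=C(C)C)c1OCOC
F8 | step 5 | 1-[6-hydroxy-2,4-bis(methoxymethoxy)-3-(3-methylbut-2-en-1-yl)phenyl]-5-methylhex-4-en-1-ol (racemic) | CC(C)=CCCC(O)c1c(O)cc(OCOC)c(CC=C(C)C)c1OCOC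
F0 | step 10 | none | none
F0 | step 15 | none | none
A1 | alternative 1 | cudraflavone C 2',4'-bis(methoxymethyl) ether | CC(C)=CCc1c(O)cc2oc(-c3ccc(OCOC)cc3OCOC)c(CC=C(C)C)c(=O)c2c1O
A2 | alternative 1 | methyl 4-{6-[2,4-bis(methoxymethoxy)phenyl]-5-(3-methylbut-2-en-1-yl)-4-oxo-4H-pyran-2-yl}-2-(3-methylbut-2-en-1-yl)-3-oxobutanoate (racemic) | COC(=O)C(CC=C(C)C)C(=O)Cc1cc(=O)c(CC=C(C)C)c(-c2ccc(OCOC)cc2OCOC)o1
A3 | alternative 2 | cudraflavone C 5,7,2',4'-tetrakis(methoxymethyl) ether | COCOc1ccc(-c2oc3cc(OCOC)c(CC=C(C)C)c(OCOC)c3c(=O)c2CC=C(C)C)c(OCOC)c1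
A4 | alternative 2 | 3,5-bis(methoxymethoxy)-4-(3-methylbut-2-en-1-yl)-2-(trimethylsilyl)phenyl trifluoromethanesulfonate | COCOc1cc(OS(=O)(=O)C(F)(F)F)c([Si](C)(C)C)c(OCOC)c1CC=C(C)C
A5 | alternative 2 | 3-[2,4-bis(methoxymethoxy)phenyl]-3-methoxy-2-(3-methylbut-2-en-1-yl)prop-2-enoic acid (alkene geometry immaterial) | COC(=C(CC=C(C)C)C(=O)O)c1ccc(OCOC)cc1OCOC
A6 | alternative 3 | cudraflavone C 7-triisopropylsilyl 2',4'-bis(methoxymethyl) ether | CC(C)=CCc1c(O[Si](C(C)C)(C(C)C)C(C)C)cc2oc(-c3ccc(OCOC)cc3OCOC)c(CC=C(C)C)c(=O)c2c1O
A7 | alternative 3 | 6-(2-diazoacetyl)-2-[2,4-bis(methoxymethoxy)phenyl]-3-(3-methylbut-2-en-1-yl)-4H-pyran-4-one | [N-]=[N+]=CC(=O)c1cc(=O)c(CC=C(C)C)c(-c2ccc(OCOC)cc2OCOC)o1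
A8 | alternative 3 | triisopropyl[(5-methylhex-4-en-1-yn-1-yl)oxy]silane | CC(C)=CCC#CO[Si](C(C)C)(C(C)C)C(C)C
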